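## Analysis of the target

The target is a sesquineolignan in which an aryltetralin is joined through an aryl alkyl ether to an arylpropanol. Locants used throughout: tetralin C1–C8a, ring A the fused arene (7-OH, 6-OMe), ring B the saturated ring, ring C the guaiacyl ring on C1, ring D the guaiacyl ring of the side chain, C7' the carbinol carbon and C8' the methyl-bearing carbon that carries the ether oxygen of ring C. Ring B holds three contiguous stereocentres, C1 (S), C2 (S) and C3 (R); the C1 aryl is trans to the C2 methyl and the two methyls are trans to each other, so all three substituents can sit equatorially on a half-chair. The side chain holds two more, C7' (S) and C8' (R), in the erythro relationship; ring C insulates them from the tetralin centres, so each set must be fixed in absolute terms. Sensitive points are the two free phenols, the para-hydroxybenzylic alcohol at C7' (it ionises to a quinone methide under acid or strong base and can be hydrogenolysed), and C8', which epimerises easily while C7' is a ketone. The difficulty lies in ring B: C2, C3 and C4 carry only methyl groups and hydrogen, so carbonyl-based ring constructions need later deoxygenations, and the two nearly identical guaiacol oxygens on rings A and C must be told apart because only the ring C oxygen bears the side chain. The strategy rests on the fact that rings A and C, C1–C4 and the two methyls are two (E)-propenylguaiacol units joined head to head: C2–C3 links the two methyl-bearing carbons, and C1–C8a links the benzylic carbon of the ring C unit to the ring A carbon para to its methoxy group.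

## Retrosynthetic reasoning

20 ⇒ 19. Only the O–acyl bond of the ring A pivalate and the O–Si bond of the ring D silyl ether are cut. Both groups are chosen so that one mild methanolysis removes them; acidic or hydrogenolytic end-games are avoided because of the C7' benzylic alcohol. The forward step must free two phenols without touching C7' or C8'.

19 ⇒ 18. The C7'–H bond is cut, leading back to aryl ketone 18. This places the creation of C7' after that of C8', so the existing ether stereocentre can direct the hydride; a chelation-controlled reduction has to deliver the erythro (7'S) alcohol.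

18 ⇒ 13 + 17. The bond between C7' and ring D is cut to Weinreb amide 13 and Grignard reagent 17, the latter from bromide 16, itself from bromophenol 14 and silyl chloride 15. Cutting here keeps the epimerisable ketone out of the route until the step before its reduction and brings ring D in as a simple protected aryl nucleophile. The forward addition must stop at the ketone and leave C8' and the aryl pivalate intact.

13 ⇒ 9 + 12. The C8'–O bond to ring C is cut. Phenol 9 is the nucleophile; hydroxy amide 12, one step from ester 10 and amine salt 11, is the electrophile. A Mitsunobu reaction with inversion turns the (S) centre of the chiral pool into the (R) centre of the target, so C8' needs no asymmetric synthesis.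

9 ⇒ 8. The free ring C phenol is traced back to its benzyl ether. The two guaiacol oxygens are differentiated by construction: the ring C oxygen is an ether, the ring A oxygen an ester, and hydrogenolysis unmasks only the former.

8 ⇒ 3 + 5. Two skeletal bonds, C2–C3 and C1–C8a, are cut; ring B opens and two propenylarenes result, benzyl ether 3 and pivalate 5. No other cut through ring B gives two pieces that already hold every carbon at the oxidation level of the target. The forward reaction must do four things:
- couple the alkenes at their methyl-bearing carbons;
- close ring B by attack of ring A on the benzylic carbon next to ring C;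
- set C1, C2 and C3 all-trans in one absolute sense;
- prefer the crossed product over the homodimers.

The different O-substituents make 3 the easier alkene to oxidise, and a chiral counter-ion is to supply the absolute sense.

3 ⇒ 1 + 2 and 5 ⇒ 1 + 4. Both alkenes come from the same commercial phenol 1, by O-benzylation with 2 and O-acylation with 4, so each partner of the key step is one step from purchase.

## Alternatives that were turned down

Alternative 1: The bond from C1 to ring C and the C2–CH3 bond are cut together; ring B stays open. Forward, the (Z)-alkenyl boronate A2 is converted into its four-coordinate methyl ate complex. An arylpalladium species made from triflate A3 with a chiral bisphosphine then triggers the shift of methyl from boron to C2 while the ring C aryl is delivered to C1, giving boronate A1.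
- For: this conjunctive coupling is an established enantioselective process, so C1 and C2 would be set by catalyst control with a predictability the chosen strategy lacks, and the C2–B bond is a handle for stereospecific homologation.
- Against: the step closes no ring and sets two of three centres. C3 with its methyl and then C4 need two further boron homologations, ring B must be closed by an alkyl–aryl coupling onto the ring A chloride, and A2 (chlorinated, silylated, Z-configured) needs several steps itself.
- Comparison: the stage corresponding to 8 would take well over ten steps instead of three. On stereochemical reliability alternative 1 is the stronger; the chosen strategy offers in exchange both ring B bonds, the ring and all three centres in one redox-neutral step from two one-step compounds.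

Alternative 2: C1–C2 and C3–C4 are cut, a Diels–Alder disconnection of ring B. Forward, ultraviolet light converts benzaldehyde A5 into its photoenol (the hydroxy-ortho-quinodimethane of A5), which adds crotonate A6 to give tetralin A4.
- For: like the chosen step it forms two C–C bonds and ring B at once and fixes the relative configuration of C1–C3 through an endo transition state. The reaction type is known, so the ring construction is better precedented than in the chosen strategy.
- Against: A4 carries a C4 hydroxyl and a C3 ester that the target lacks. The ester must be taken down to methyl and the benzylic hydroxyl removed, about four corrective steps. A β-substituted acrylate is a sluggish partner for a short-lived photoenol, and the geometry of the diene terminus that becomes C1 is not secured. Nothing controls absolute configuration, and A5 needs its own multistep synthesis with three phenol protecting groups.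
- Comparison: the chosen strategy needs no corrective redox steps, because 3 and 5 already have the oxidation level of the target at every carbon.

Alternative 3: Only C1–C2 is cut; ring B is closed by intramolecular conjugate addition. Forward, mild acid dehydrates diaryl carbinol A8 to the para-quinone methide of ring C, and the enamine formed from the tethered aldehyde and a secondary amine attacks the methide carbon in a six-membered closure to give aldehyde A7.
- For: enamine additions to para-quinone methides are well precedented. C3 is set beforehand and relays its configuration to C2 and C1 through an all-equatorial chair, so absolute control does not depend on an untested catalyst. The ring C phenol emerges free exactly where the side chain goes, one deprotection fewer than in the chosen route.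
- Against: one bond and two centres only. A8 needs a long linear synthesis including an asymmetric step for C3, and the formyl group of A7 must be reduced to methyl in two or three steps at a centre that is epimerisable while the aldehyde is present.
- Comparison: alternative 3 is the safer but markedly longer plan; the chosen strategy trades that safety for three steps to tetralin 8.

Key step: step 3

Remark (assumption): isoeugenol is used as its commercially available pure (E) isomer. Which enantiomer of the chiral anion leads to the (1S,2S,3R) series cannot be derived from a model, so step 3 uses whichever enantiomer a first screen identifies.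

Definitions: bpz = 2,2'-bipyrazine. IDPi− = imidodiphosphorimidate anion N[P(=NSO2CF3)(O2Ar*)]2−, in which each O2Ar* is 3,3'-bis[3,5-bis(trifluoromethyl)phenyl]-1,1'-binaphthalene-2,2'-diolate, both of the same configuration.

## Route

Step 1
Reactants: 1 (E)-isoeugenol, 2-methoxy-4-[(E)-prop-1-enyl]phenol; 2 benzyl bromide
Product: 3 1-(benzyloxy)-2-methoxy-4-[(E)-prop-1-enyl]benzene
Conditions: BnBr, K2CO3, acetone, reflux
Reagents that add atoms: benzyl bromide (2), BrCc1ccccc1
Why: Williamson etherification of the phenoxide (SN2 on benzyl bromide); the propenyl double bond and its (E) geometry are not affected by carbonate base, and the benzyl ether leaves this arene the stronger electron donor of the two key-step partners.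

Step 2
Reactants: 1 (E)-isoeugenol; 4 pivaloyl chloride
Product: 5 2-methoxy-4-[(E)-prop-1-enyl]phenyl pivalate
Conditions: PivCl, Et3N, 4-(dimethylamino)pyridine (5 mol %), CH2Cl2, 0 °C → rt
Reagents that add atoms: pivaloyl chloride (4), CC(C)(C)C(=O)Cl
Why: Nucleophile-catalysed O-acylation of the phenol; the acyl group withdraws electron density from the oxygen and so raises the oxidation potential of this alkene above that of 3, and the hindered ester withstands hydrogenolysis and Mitsunobu conditions.

Step 3
Reactants: 3 1-(benzyloxy)-2-methoxy-4-[(E)-prop-1-enyl]benzene; 5 2-methoxy-4-[(E)-prop-1-enyl]phenyl pivalate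
Product: 8 (1S,2S,3R)-1-(4-benzyloxy-3-methoxyphenyl)-6-methoxy-2,3-dimethyl-1,2,3,4-tetrahydronaphthalen-7-yl pivalate, via distonic radical cation 6 (not isolated), via C4 benzylic radical 7 (not isolated)
Conditions: [Ru(bpz)3][IDPi]2 (2 mol %; the IDPi enantiomer that furnishes (1S,2S,3R)-8), 2,4,6-iPr3C6H2SH (10 mol %), 5 (4 equiv), 3 added over 8 h, degassed CH2Cl2/PhMe 1:1, 450 nm LEDs, −40 °C
Reagents that add atoms: none
Why: Proposed new method: the excited divalent ruthenium complex [Ru(bpz)3]2+ is strong enough to oxidise ether 3 but not ester 5, so only 3 becomes a radical cation, which in the non-polar medium stays paired with a chiral IDPi anion; the β-carbon of neutral 5 adds to the β-carbon of this radical cation (C2–C3) to give distonic species 6, with the positive charge on C1 next to the para-benzyloxy ring C and the unpaired electron on the ring A benzylic carbon C4. Ring A then attacks C1 through C8a, the carbon para to its methoxy group, in a cationic six-membered Friedel–Crafts closure of ring B (6-endo if the C4a–C8a arene bond is taken as the reacting π-bond) through a chair-like transition state, and loss of the arenium proton to the IDPi anion leaves benzylic radical 7. The reduced complex [Ru(bpz)3]+ is not reducing enough to turn a simple benzylic radical into its anion, so the loop is closed by a thiol relay: the arenethiol gives a hydrogen atom to C4, the thiyl radical takes the electron back from [Ru(bpz)3]+, and the thiolate is reprotonated by the IDPi acid, which makes the whole process an isomerisation of 3 plus 5 without stoichiometric reagents. The closest known reactions are the photoredox radical-cation [2+2] cycloadditions of anethole-type β-methylstyrenes, the acridinium/disulfide formal [4+2] cyclodimerisation of styrenes to 1-aryltetralins, and radical-cation cycloadditions steered by IDPi counter-anions; a crossed and enantioselective [4+2] of two β-methylstyrenes has not been described. C2 and C3 arise in the C–C bond formation, which is reversible (cyclobutanes formed from 6 are reopened by re-oxidation, whereas 8 is not), and are sorted in the ring closure, where the chair with both methyl groups equatorial gives the trans-2,3 relationship; C1 is set in the same closure with the ring C aryl equatorial, hence 1,2-trans; the absolute sense of all three has to come from the IDPi anion that accompanies the C1 cation into the enantio-determining closure. The step needs crossed instead of homo-coupling, which the oxidation-potential gap between 3 and 5, the excess of 5 and the slow addition of 3 should secure; closure onto C1 and not onto C4, which follows from the cation residing next to the better donor ring C so that ring A must be the nucleophile; and attack para and not ortho to the ring A methoxy group, the ortho carbon being flanked by two substituents.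

Step 4
Reactants: 8 (1S,2S,3R)-1-(4-benzyloxy-3-methoxyphenyl)-6-methoxy-2,3-dimethyl-1,2,3,4-tetrahydronaphthalen-7-yl pivalate
Product: 9 (1S,2S,3R)-1-(4-hydroxy-3-methoxyphenyl)-6-methoxy-2,3-dimethyl-1,2,3,4-tetrahydronaphthalen-7-yl pivalate
Conditions: H2 (1 atm), 10% Pd/C, EtOAc/EtOH, rt
Reagents that add atoms: none
Why: Catalytic hydrogenolysis of the benzyl aryl ether; the aryl pivalate, the methyl ethers and the diarylmethine C1–H bond are inert under these neutral conditions, so only the ring C oxygen is set free and no stereocentre is touched.

Step 5
Reactants: 10 ethyl (S)-lactate; 11 N,O-dimethylhydroxylamine hydrochloride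
Product: 12 (S)-2-hydroxy-N-methoxy-N-methylpropanamide
Conditions: MeNHOMe·HCl, iPrMgCl (excess), THF, −20 → 0 °C
Reagents that add atoms: N,O-dimethylhydroxylamine hydrochloride (11), CNOC.Cl
Why: Weinreb amide formation by attack of the chloromagnesium amide on the ester; the α-stereocentre is protected from enolisation by its magnesium alkoxide and is carried through unchanged.

Step 6
Reactants: 9 (1S,2S,3R)-1-(4-hydroxy-3-methoxyphenyl)-6-methoxy-2,3-dimethyl-1,2,3,4-tetrahydronaphthalen-7-yl pivalate; 12 (S)-2-hydroxy-N-methoxy-N-methylpropanamide
Product: 13 (2R)-N-methoxy-N-methyl-2-{2-methoxy-4-[(1S,2S,3R)-6-methoxy-2,3-dimethyl-7-(pivaloyloxy)-1,2,3,4-tetrahydronaphthalen-1-yl]phenoxy}propanamide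
Conditions: PPh3, diisopropyl azodicarboxylate, THF, 0 °C → rt
Reagents that add atoms: (S)-2-hydroxy-N-methoxy-N-methylpropanamide (12), C[C@H](O)C(=O)N(C)OC
Why: Mitsunobu etherification: the alcohol of 12 is activated as its oxyphosphonium salt and displaced by the phenoxide of 9 in an SN2 step accelerated by the adjacent carbonyl group, so C8' is set as R by inversion of the (S) centre of 12; the pivalate is untouched.

Step 7
Reactants: 14 4-bromo-2-methoxyphenol; 15 tert-butyldimethylsilyl chloride
Product: 16 (4-bromo-2-methoxyphenoxy)(tert-butyl)dimethylsilane
Conditions: TBSCl, imidazole, DMF, rt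
Reagents that add atoms: tert-butyldimethylsilyl chloride (15), CC(C)(C)[Si](C)(C)Cl
Why: Silylation of the phenol with imidazole as base and nucleophilic catalyst; the aryl silyl ether withstands Grignard formation and is removed by base at the end.

Step 8
Reactants: 13 (2R)-N-methoxy-N-methyl-2-{2-methoxy-4-[(1S,2S,3R)-6-methoxy-2,3-dimethyl-7-(pivaloyloxy)-1,2,3,4-tetrahydronaphthalen-1-yl]phenoxy}propanamide; 16 (4-bromo-2-methoxyphenoxy)(tert-butyl)dimethylsilane
Product: 18 (2R)-1-[4-(tert-butyldimethylsilyloxy)-3-methoxyphenyl]-2-{2-methoxy-4-[(1S,2S,3R)-6-methoxy-2,3-dimethyl-7-(pivaloyloxy)-1,2,3,4-tetrahydronaphthalen-1-yl]phenoxy}propan-1-one, via arylmagnesium bromide 17 (not isolated)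
Conditions: 16, Mg, THF, 40 °C; then 13, THF, −20 → 0 °C; aq NH4Cl, 0 °C
Reagents that add atoms: aryl bromide 16 (as its Grignard reagent 17), COc1cc(Br)ccc1O[Si](C)(C)C(C)(C)C
Why: Weinreb ketone synthesis: Grignard reagent 17 adds once to the amide and the magnesium chelate of the tetrahedral adduct persists until the quench, so no over-addition occurs and the ketone with its epimerisable C8' centre appears only on cold, weakly acidic work-up; the α-oxygenated amide should react faster than the hindered aryl pivalate at this temperature.

Step 9
Reactants: 18 (2R)-1-[4-(tert-butyldimethylsilyloxy)-3-methoxyphenyl]-2-{2-methoxy-4-[(1S,2S,3R)-6-methoxy-2,3-dimethyl-7-(pivaloyloxy)-1,2,3,4-tetrahydronaphthalen-1-yl]phenoxy}propan-1-one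
Product: 19 (1S,2R)-1-[4-(tert-butyldimethylsilyloxy)-3-methoxyphenyl]-2-{2-methoxy-4-[(1S,2S,3R)-6-methoxy-2,3-dimethyl-7-(pivaloyloxy)-1,2,3,4-tetrahydronaphthalen-1-yl]phenoxy}propan-1-ol
Conditions: Zn(BH4)2, Et2O/CH2Cl2, −30 → 0 °C
Reagents that add atoms: none
Why: Chelation-controlled (Cram chelate) hydride reduction: zinc bridges the carbonyl oxygen and the C8' ether oxygen, assisted by the neighbouring ring C methoxy group, and hydride enters from the face of the C8' hydrogen, which sets C7' as S (erythro); Zn(BH4)2 does not reduce the pivalate or cleave the silyl ether.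

Step 10
Reactants: 19 (1S,2R)-1-[4-(tert-butyldimethylsilyloxy)-3-methoxyphenyl]-2-{2-methoxy-4-[(1S,2S,3R)-6-methoxy-2,3-dimethyl-7-(pivaloyloxy)-1,2,3,4-tetrahydronaphthalen-1-yl]phenoxy}propan-1-ol
Product: 20 (1S,2R)-1-(4-hydroxy-3-methoxyphenyl)-2-{4-[(1S,2S,3R)-7-hydroxy-6-methoxy-2,3-dimethyl-1,2,3,4-tetrahydronaphthalen-1-yl]-2-methoxyphenoxy}propan-1-ol
Conditions: NaOMe (4 equiv), MeOH/THF, 0 °C → rt; then AcOH
Reagents that add atoms: none
Why: Base-mediated methanolysis: methoxide transesterifies the aryl pivalate and attacks silicon of the aryl silyl ether, both with phenoxide as leaving group; at or below room temperature the ring D phenoxide should not expel the C7' hydroxide, so C7' and C8' are retained and the acetic acid quench returns the free phenols of 20.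

## Compound list

1 | (E)-isoeugenol, 2-methoxy-4-[(E)-prop-1-enyl]phenol | C/C=C/c1ccc(O)c(OC)c1 | starting material
2 | benzyl bromide | BrCc1ccccc1 | starting material
3 | 1-(benzyloxy)-2-methoxy-4-[(E)-prop-1-enyl]benzene | C/C=C/c1ccc(OCc2ccccc2)c(OC)c1 | intermediate
4 | pivaloyl chloride | CC(C)(C)C(=O)Cl | starting material
5 | 2-methoxy-4-[(E)-prop-1-enyl]phenyl pivalate | C/C=C/c1ccc(OC(=O)C(C)(C)C)c(OC)c1 | intermediate
6 | distonic radical cation: 1-(4-benzyloxy-3-methoxyphenyl)-2,3-dimethyl-4-(3-methoxy-4-pivaloyloxyphenyl)butane chain with cation at C1 and radical at C4, C2 and C3 configured as in 8 | COc1cc([CH+][C@@H](C)[C@H](C)[CH]c2ccc(OC(=O)C(C)(C)C)c(OC)c2)ccc1OCc1ccccc1 | intermediate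
7 | C4 benzylic radical of 8: 1-(4-benzyloxy-3-methoxyphenyl)-6-methoxy-2,3-dimethyl-7-pivaloyloxy-1,2,3,4-tetrahydronaphthalen-4-yl, C1–C3 configured as in 8 | COc1cc([C@H]2c3cc(OC(=O)C(C)(C)C)c(OC)cc3[CH][C@@H](C)[C@@H]2C)ccc1OCc1ccccc1 | intermediate
8 | (1S,2S,3R)-1-(4-benzyloxy-3-methoxyphenyl)-6-methoxy-2,3-dimethyl-1,2,3,4-tetrahydronaphthalen-7-yl pivalate | COc1cc([C@H]2c3cc(OC(=O)C(C)(C)C)c(OC)cc3C[C@@H](C)[C@@H]2C)ccc1OCc1ccccc1 | intermediate
9 | (1S,2S,3R)-1-(4-hydroxy-3-methoxyphenyl)-6-methoxy-2,3-dimethyl-1,2,3,4-tetrahydronaphthalen-7-yl pivalate | COc1cc([C@H]2c3cc(OC(=O)C(C)(C)C)c(OC)cc3C[C@@H](C)[C@@H]2C)ccc1O | intermediate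
10 | ethyl (S)-lactate | CCOC(=O)[C@H](C)O | starting material
11 | N,O-dimethylhydroxylamine hydrochloride | CNOC.Cl | starting material
12 | (S)-2-hydroxy-N-methoxy-N-methylpropanamide | C[C@H](O)C(=O)N(C)OC | intermediate
13 | (2R)-N-methoxy-N-methyl-2-{2-methoxy-4-[(1S,2S,3R)-6-methoxy-2,3-dimethyl-7-(pivaloyloxy)-1,2,3,4-tetrahydronaphthalen-1-yl]phenoxy}propanamide | CON(C)C(=O)[C@@H](C)Oc1ccc([C@H]2c3cc(OC(=O)C(C)(C)C)c(OC)cc3C[C@@H](C)[C@@H]2C)cc1OC | intermediate
14 | 4-bromo-2-methoxyphenol | COc1cc(Br)ccc1O | starting material
15 | tert-butyldimethylsilyl chloride | CC(C)(C)[Si](C)(C)Cl | starting material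
16 | (4-bromo-2-methoxyphenoxy)(tert-butyl)dimethylsilane | COc1cc(Br)ccc1O[Si](C)(C)C(C)(C)C | intermediate
17 | [4-(tert-butyldimethylsilyloxy)-3-methoxyphenyl]magnesium bromide | COc1cc([Mg]Br)ccc1O[Si](C)(C)C(C)(C)C | intermediate
18 | (2R)-1-[4-(tert-butyldimethylsilyloxy)-3-methoxyphenyl]-2-{2-methoxy-4-[(1S,2S,3R)-6-methoxy-2,3-dimethyl-7-(pivaloyloxy)-1,2,3,4-tetrahydronaphthalen-1-yl]phenoxy}propan-1-one | COc1cc(C(=O)[C@@H](C)Oc2ccc([C@H]3c4cc(OC(=O)C(C)(C)C)c(OC)cc4C[C@@H](C)[C@@H]3C)cc2OC)ccc1O[Si](C)(C)C(C)(C)C | intermediate
19 | (1S,2R)-1-[4-(tert-butyldimethylsilyloxy)-3-methoxyphenyl]-2-{2-methoxy-4-[(1S,2S,3R)-6-methoxy-2,3-dimethyl-7-(pivaloyloxy)-1,2,3,4-tetrahydronaphthalen-1-yl]phenoxy}propan-1-ol | COc1cc([C@H](O)[C@@H](C)Oc2ccc([C@H]3c4cc(OC(=O)C(C)(C)C)c(OC)cc4C[C@@H](C)[C@@H]3C)cc2OC)ccc1O[Si](C)(C)C(C)(C)C | intermediate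
20 | (1S,2R)-1-(4-hydroxy-3-methoxyphenyl)-2-{4-[(1S,2S,3R)-7-hydroxy-6-methoxy-2,3-dimethyl-1,2,3,4-tetrahydronaphthalen-1-yl]-2-methoxyphenoxy}propan-1-ol (CID53359464) | COc1cc([C@H](O)[C@@H](C)Oc2ccc([C@H]3c4cc(O)c(OC)cc4C[C@@H](C)[C@@H]3C)cc2OC)ccc1O | target

## Step count and least certain steps

Total step count: 10. Longest linear sequence: 7 steps (steps 1, 3, 4, 6, 8, 9, 10, from 1 to 20).

**Step 3 (key step, proposed new method).**
- Most likely failure: little or no transfer of chirality. The anion may be only loosely associated with a charge that is delocalised over ring C, and the new bond forms on the far side of that cation. A racemic background through solvent-separated ions, or through Brønsted-acid catalysis by the IDPi acid released on rearomatisation, would add to this.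
- Further failure processes: homo-coupling of 3 if its stationary concentration is not kept low; ring closure in the reverse sense (ring C onto C4); thiol–ene addition of the co-catalyst; hydrogen loss at the benzylic OCH2 of the ether radical cation.
- Fallback: absolute configuration from resolution instead of catalysis. It sets out from 3 and 5. These are cyclodimerised under the established non-asymmetric formal [4+2] conditions for styrenes (9-mesityl-10-methylacridinium tetrafluoroborate, (PhS)2, 1,2-dichloroethane, blue LEDs, rt, 5 in excess), which should give the racemic all-trans tetralin pivalate F1. Its enantiomers are separated by preparative HPLC on a chiral stationary phase (amylose tris(3,5-dimethylphenylcarbamate)); the (1S,2S,3R) enantiomer is 8, where the route is rejoined.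

**Step 8.**
- Most likely failure: competing attack of the Grignard reagent on the aryl pivalate, because an aryl ester is an activated ester despite its bulk; and partial epimerisation at C8' once the ketone is liberated.
- Fallback: carry ring A as its magnesium phenoxide. It sets out from 13. The pivalate is removed with K2CO3 in MeOH at rt to give phenol amide F3. Treatment with 3 equiv of 17 (the first equivalent deprotonates the phenol) should give phenol ketone F4. Zn(BH4)2 reduction as in step 9 gives the erythro alcohol F5, and the conditions of step 10 remove the silyl group, which rejoins the route at 20.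

**Step 9.**
- Most likely failure: insufficient facial selectivity. An aryloxy oxygen is a weak ligand, so the open Felkin–Anh pathway to the threo (7'R) alcohol can compete with the chelate.
- Fallback: reagent control instead of substrate control. It sets out from 18 and uses a CBS reduction with (S)-2-methyl-CBS-oxazaborolidine ((3aS)-1-methyl-3,3-diphenyltetrahydro-1H,3H-pyrrolo[1,2-c][1,3,2]oxazaborole) and BH3·SMe2 in toluene at −20 °C. By the usual model (aryl as the large group) this should deliver the 7'S alcohol, returning to the route at 19. The fallback makes no new compound (F0).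

**Step 6.**
- Most likely failure: slow coupling of the secondary alcohol next to a tertiary amide, with elimination of the activated alcohol or incomplete inversion.
- Fallback: a preformed sulfonate instead of in-situ activation. It sets out from 12, which is converted with TsCl, Et3N and 4-(dimethylamino)pyridine in CH2Cl2 into tosylate F2. Phenol 9 displaces it with K2CO3 in MeCN at 60 °C by SN2 with inversion, which returns to the route at 13.

**Step 10.**
- Most likely failure: base-induced damage to the product during a slow pivalate methanolysis, namely expulsion of the C7' hydroxide from the ring D phenoxide (quinone methide formation), with epimerisation at C7' or elimination.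
- Fallback: fluoride and reductive cleavage instead of methoxide. It sets out from 19. Bu4NF buffered with AcOH in THF at 0 °C removes the silyl group to give pivalate triol F6. iBu2AlH in CH2Cl2 at −78 °C then cleaves the pivalate reductively, which returns to the route at 20.

## Further compounds

F1 | step 3 | racemic 1-(4-benzyloxy-3-methoxyphenyl)-6-methoxy-2,3-dimethyl-1,2,3,4-tetrahydronaphthalen-7-yl pivalate, all-trans: 8 together with its (1R,2R,3S) enantiomer | COc1cc([C@H]2c3cc(OC(=O)C(C)(C)C)c(OC)cc3C[C@@H](C)[C@@H]2C)ccc1OCc1ccccc1.COc1cc([C@@H]2c3cc(OC(=O)C(C)(C)C)c(OC)cc3C[C@H](C)[C@H]2C)ccc1OCc1ccccc1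
F2 | step 6 | (2S)-1-[methoxy(methyl)amino]-1-oxopropan-2-yl 4-methylbenzenesulfonate | C[C@H](OS(=O)(=O)c1ccc(C)cc1)C(=O)N(C)OC
F3 | step 8 | (2R)-2-{4-[(1S,2S,3R)-7-hydroxy-6-methoxy-2,3-dimethyl-1,2,3,4-tetrahydronaphthalen-1-yl]-2-methoxyphenoxy}-N-methoxy-N-methylpropanamide | CON(C)C(=O)[C@@H](C)Oc1ccc([C@H]2c3cc(O)c(OC)cc3C[C@@H](C)[C@@H]2C)cc1OC
F4 | step 8 | (2R)-1-[4-(tert-butyldimethylsilyloxy)-3-methoxyphenyl]-2-{4-[(1S,2S,3R)-7-hydroxy-6-methoxy-2,3-dimethyl-1,2,3,4-tetrahydronaphthalen-1-yl]-2-methoxyphenoxy}propan-1-one | COc1cc(C(=O)[C@@H](C)Oc2ccc([C@H]3c4cc(O)c(OC)cc4C[C@@H](C)[C@@H]3C)cc2OC)ccc1O[Si](C)(C)C(C)(C)C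
F5 | step 8 | (1S,2R)-1-[4-(tert-butyldimethylsilyloxy)-3-methoxyphenyl]-2-{4-[(1S,2S,3R)-7-hydroxy-6-methoxy-2,3-dimethyl-1,2,3,4-tetrahydronaphthalen-1-yl]-2-methoxyphenoxy}propan-1-ol | COc1cc([C@H](O)[C@@H](C)Oc2ccc([C@H]3c4cc(O)c(OC)cc4C[C@@H](C)[C@@H]3C)cc2OC)ccc1O[Si](C)(C)C(C)(C)C
F0 | step 9 | none | none
F6 | step 10 | (1S,2R)-1-(4-hydroxy-3-methoxyphenyl)-2-{2-methoxy-4-[(1S,2S,3R)-6-methoxy-2,3-dimethyl-7-(pivaloyloxy)-1,2,3,4-tetrahydronaphthalen-1-yl]phenoxy}propan-1-ol | COc1cc([C@H](O)[C@@H](C)Oc2ccc([C@H]3c4cc(OC(=O)C(C)(C)C)c(OC)cc4C[C@@H](C)[C@@H]3C)cc2OC)ccc1O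
A1 | alternative 1 | 2-[(1S,2R)-1-(4-benzyloxy-3-methoxyphenyl)-1-(2-chloro-4-methoxy-5-triisopropylsilyloxyphenyl)propan-2-yl]-4,4,5,5-tetramethyl-1,3,2-dioxaborolane | COc1cc([C@H]([C@@H](C)B2OC(C)(C)C(C)(C)O2)c2cc(O[Si](C(C)C)(C(C)C)C(C)C)c(OC)cc2Cl)ccc1OCc1ccccc1
A2 | alternative 1 | 2-[(Z)-2-(2-chloro-4-methoxy-5-triisopropylsilyloxyphenyl)ethenyl]-4,4,5,5-tetramethyl-1,3,2-dioxaborolane | COc1cc(Cl)c(/C=C\B2OC(C)(C)C(C)(C)O2)cc1O[Si](C(C)C)(C(C)C)C(C)C
A3 | alternative 1 | 4-benzyloxy-3-methoxyphenyl trifluoromethanesulfonate | COc1cc(OS(=O)(=O)C(F)(F)F)ccc1OCc1ccccc1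
A4 | alternative 2 | methyl 1-(4-allyloxy-3-methoxyphenyl)-7-benzyloxy-4-hydroxy-6-methoxy-2-methyl-1,2,3,4-tetrahydronaphthalene-3-carboxylate (target numbering; C1, C2, C3 all-trans, 4-OH cis to the ester) | COc1cc([C@H]2c3cc(OCc4ccccc4)c(OC)cc3[C@@H](O)[C@@H](C(=O)OC)[C@@H]2C)ccc1OCC=C
A5 | alternative 2 | 2-[(4-allyloxy-3-methoxyphenyl)methyl]-4-benzyloxy-5-methoxybenzaldehyde | COc1cc(C=O)c(Cc2ccc(OCC=C)c(OC)c2)cc1OCc1ccccc1
A6 | alternative 2 | methyl (E)-but-2-enoate | C/C=C/C(=O)OC
A7 | alternative 3 | 7-benzyloxy-1-(4-hydroxy-3-methoxyphenyl)-6-methoxy-3-methyl-1,2,3,4-tetrahydronaphthalene-2-carbaldehyde (target numbering; all-trans) | COc1cc([C@H]2c3cc(OCc4ccccc4)c(OC)cc3C[C@@H](C)[C@@H]2C=O)ccc1O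
A8 | alternative 3 | (3R)-4-{4-benzyloxy-2-[hydroxy(4-hydroxy-3-methoxyphenyl)methyl]-5-methoxyphenyl}-3-methylbutanal | COc1cc(C(O)c2cc(OCc3ccccc3)c(OC)cc2C[C@@H](C)CC=O)ccc1O
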